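**Plan**

- Retrosynthesis: the C1'–O ester bond is cut first, then ring A of the naphthazarin at C4–C3, C2–C1 and C1–C8a (benzannulation of an aryl carbene complex of chromium with a terminal enyne and one CO), then the C1'–C(alkyne) bond and the C2'=C3' alkene of the enyne.
- Enabling feature: ring A (C1, C2, C3, C4, C4a, C8a) carries its only carbon substituent at C2 and ring B (C5 to C8) is symmetrically 5,8-dioxygenated. C2–C3 can therefore be a terminal alkyne whose propargylic carbon is C1', C1 a CO ligand, C4 the carbene carbon and C4a/C8a two carbons of a bought benzene ring.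
- Forward: ring B is bought as 2-bromohydroquinone and turned into the carbene complex (steps 1–2); the side-chain enyne is made in steps 3–7; ring A is closed around the side chain in step 8; oxidation to the quinone, deprotection and esterification finish the synthesis (steps 9–11).
- Stereochemistry: C1' (R) is set by ligand-controlled zinc/ProPhenol alkynylation of an enal (step 5) and is a spectator afterwards; the (E)-alkene comes from cross-metathesis; the acyl stereocentre is bought as (R)-2-methylbutanoic acid.

Key step: step 8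

Assumption: the (S,S) hand of ProPhenol is taken to direct alkynyl transfer to the Si face of the (E)-enal, which gives the (R) carbinol. This sense is not certain; the configuration would be checked by Mosher ester analysis of the first batch, and the equally available (R,R) ligand used if it proved opposite.

**Route**

Step 1
Reactants: 1 2-bromohydroquinone (2-bromobenzene-1,4-diol)
Product: 2 2-bromo-1,4-bis(methoxymethoxy)benzene
Conditions: MOMCl (3 equiv), i-Pr2NEt (4 equiv), CH2Cl2, 0 °C → rt
Reagents that add atoms: chloromethyl methyl ether, COCCl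
Why: Base-mediated O-alkylation of both phenols with the reactive α-chloro ether (methoxymethyl ether formation) should be clean, and the acetals tolerate n-BuLi and zerovalent chromium while remaining removable with acid at the end.

Step 2
Reactants: 2 2-bromo-1,4-bis(methoxymethoxy)benzene; 3 chromium hexacarbonyl Cr(CO)6
Product: 6 pentacarbonyl[[2,5-bis(methoxymethoxy)phenyl](methoxy)methylidene]chromium, via 2,5-bis(methoxymethoxy)phenyllithium 4 (not isolated), via lithium pentacarbonyl(aroyl)chromate 5 (not isolated)
Conditions: n-BuLi (1.05 equiv), THF, −78 °C; cannulate onto Cr(CO)6, THF, −78 °C → rt; concentrate; MeOTf (1.5 equiv), CH2Cl2, 0 °C → rt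
Reagents that add atoms: methyl trifluoromethanesulfonate, COS(=O)(=O)C(F)(F)F
Why: Fischer carbene synthesis: fast Br/Li exchange (the ortho acetal oxygen stabilises the aryllithium), addition of the aryllithium to a CO ligand of Cr(CO)6 to give the acylchromate, and O-methylation of its hard oxygen by MeOTf.

Step 3
Reactants: 7 2-methylbut-3-en-2-ol; 8 (E)-but-2-enal (crotonaldehyde)
Product: 9 (E)-4-hydroxy-4-methylpent-2-enal
Conditions: 8 (4 equiv), second-generation Hoveyda–Grubbs catalyst RuCl2(=CH-C6H4-2-O-i-Pr)(H2IMes) (3 mol %), CH2Cl2, 40 °C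
Reagents that add atoms: none
Why: Olefin cross-metathesis in which the tertiary allylic alcohol homodimerises slowly and excess crotonaldehyde drives the exchange with loss of propene, the conjugated product forming as the (E)-isomer under thermodynamic control.

Step 4
Reactants: 9 (E)-4-hydroxy-4-methylpent-2-enal
Product: 10 (E)-4-methyl-4-(triethylsilyloxy)pent-2-enal
Conditions: TESOTf (1.2 equiv), 2,6-lutidine (1.5 equiv), CH2Cl2, −78 °C
Reagents that add atoms: triethylsilyl trifluoromethanesulfonate, CC[Si](CC)(CC)OS(=O)(=O)C(F)(F)F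
Why: Silylation of a hindered tertiary alcohol with a silyl triflate and a hindered pyridine base is standard, and the enal has no γ-hydrogen from which a silyl dienol ether could form.

Step 5
Reactants: 10 (E)-4-methyl-4-(triethylsilyloxy)pent-2-enal; 11 ethynyltrimethylsilane
Product: 13 (3R,4E)-6-methyl-6-(triethylsilyloxy)-1-(trimethylsilyl)hept-4-en-1-yn-3-ol, via methyl[(trimethylsilyl)ethynyl]zinc 12 (not isolated)
Conditions: 11 (3 equiv), Me2Zn (3 equiv), (S,S)-ProPhenol (10 mol %), Ph3P=O (20 mol %), toluene, 0 °C; then 10; aq. NH4Cl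
Reagents that add atoms: none
Why: Enantioselective alkynylation of an α,β-unsaturated aldehyde by the dinuclear zinc catalyst formed from Me2Zn and ProPhenol: the alkynylzinc adds 1,2 to the Si face of the aldehyde held in the chiral pocket, so C1' is set as (R) under ligand control.

Step 6
Reactants: 13 (3R,4E)-6-methyl-6-(triethylsilyloxy)-1-(trimethylsilyl)hept-4-en-1-yn-3-ol
Product: 14 (3R,4E)-6-methyl-6-(triethylsilyloxy)hept-4-en-1-yn-3-ol
Conditions: K2CO3 (0.2 equiv), MeOH, 0 °C
Reagents that add atoms: none
Why: Methoxide-catalysed protodesilylation cleaves the C(sp)–SiMe3 bond selectively, the O–SiEt3 ether of the tertiary alcohol and the carbinol stereocentre being inert to K2CO3 in methanol at 0 °C.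

Step 7
Reactants: 14 (3R,4E)-6-methyl-6-(triethylsilyloxy)hept-4-en-1-yn-3-ol
Product: 15 (3R,4E)-6-methyl-3,6-bis(triethylsilyloxy)hept-4-en-1-yne
Conditions: TESCl (1.2 equiv), imidazole (2 equiv), CH2Cl2, 0 °C → rt
Reagents that add atoms: chlorotriethylsilane, CC[Si](Cl)(CC)CC
Why: Routine silylation of a secondary alcohol with a silyl chloride and imidazole; the ether keeps the propargylic hydroxyl from intercepting the ketene intermediate of the next step as a lactone.

Step 8
Reactants: 6 pentacarbonyl[[2,5-bis(methoxymethoxy)phenyl](methoxy)methylidene]chromium; 15 (3R,4E)-6-methyl-3,6-bis(triethylsilyloxy)hept-4-en-1-yne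
Product: 17 4-methoxy-5,8-bis(methoxymethoxy)-2-[(1R,2E)-4-methyl-1,4-bis(triethylsilyloxy)pent-2-en-1-yl]naphthalen-1-ol, via tricarbonylchromium naphthol complex 16 (not isolated)
Conditions: 6 (1.2 equiv), THF (0.05 M, degassed), 50 °C, argon; then air, Et2O, rt; used at once in step 9
Reagents that add atoms: none
Why: Loss of one CO from 6 lets the alkyne bind and insert into the Cr=C bond with its CH terminus joined to the carbene carbon (C4–C3), CO insertion at the new carbene carbon (C2–C1) gives a chromium-bound vinylketene, and ring A closes by 6π electrocyclisation of that ketene onto C6 of the aryl group (C1–C8a) followed by tautomerisation to the naphthol, which stays η6-bound to Cr(CO)3 until air releases it. This is the Dötz benzannulation of an aryl(methoxy)carbene complex of zerovalent chromium with a terminal alkyne, the standard entry to 4-methoxy-1-naphthols. Ring closure can occur only at the one free ortho carbon, the other being blocked by a methoxymethoxy group. No stereocentre is formed, and C1' is an sp3 spectator that keeps its (R) configuration. The selectivity required is chemoselectivity for CO insertion and phenol formation over indene, furan and cyclobutenone products, which the methoxy(aryl)carbene of chromium, a terminal alkyne and THF at moderate temperature secure. Regiochemistry is not critical: the bulky propargylic carbon is expected next to the CO-derived C1, and the reverse orientation would lead to the same quinone after oxidation because ring B is symmetrically 5,8-dioxygenated.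

Step 9
Reactants: 17 4-methoxy-5,8-bis(methoxymethoxy)-2-[(1R,2E)-4-methyl-1,4-bis(triethylsilyloxy)pent-2-en-1-yl]naphthalen-1-ol
Product: 18 5,8-bis(methoxymethoxy)-2-[(1R,2E)-4-methyl-1,4-bis(triethylsilyloxy)pent-2-en-1-yl]naphthalene-1,4-dione
Conditions: PhI(OAc)2 (1.1 equiv), MeCN/H2O (4:1), 0 °C, short reaction time
Reagents that add atoms: water, O
Why: Oxidative demethylation of a para-methoxyphenol to the para-quinone with a trivalent iodine reagent: the phenol binds iodine, water adds at C4 ipso to the methoxy group and the hemiketal loses methanol, the free naphthol ring being far more oxidisable than the bis-acetal ring and the near-neutral medium sparing silyl ethers and acetals.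

Step 10
Reactants: 18 5,8-bis(methoxymethoxy)-2-[(1R,2E)-4-methyl-1,4-bis(triethylsilyloxy)pent-2-en-1-yl]naphthalene-1,4-dione
Product: 19 2-[(1R,2E)-1,4-dihydroxy-4-methylpent-2-en-1-yl]-5,8-dihydroxynaphthalene-1,4-dione
Conditions: HCl (2 M aq.), THF/i-PrOH, 0 °C → rt, stopped as soon as conversion is complete
Reagents that add atoms: none
Why: Acid hydrolysis removes the two aryl methoxymethyl acetals, which are labile because each is peri to a quinone carbonyl, and cleaves both Si–O bonds, so no C–O bond at C1' is broken and the adjacent electron-poor quinone disfavours ionisation there.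

Step 11
Reactants: 19 2-[(1R,2E)-1,4-dihydroxy-4-methylpent-2-en-1-yl]-5,8-dihydroxynaphthalene-1,4-dione; 20 (R)-2-methylbutanoic acid
Product: 21 (1R,2E)-1-(5,8-dihydroxy-1,4-dioxo-1,4-dihydronaphthalen-2-yl)-4-hydroxy-4-methylpent-2-en-1-yl (2R)-2-methylbutanoate
Conditions: 20 (1.1 equiv), DCC (1.2 equiv), DMAP (0.1 equiv), CH2Cl2, 0 °C
Reagents that add atoms: none
Why: Steglich esterification should acylate only the secondary allylic hydroxyl, since the tertiary alcohol is too hindered and the two peri hydroxyls are chelated to the quinone carbonyls (the selectivity known for side-chain acylation of 2-(1-hydroxyalkyl)naphthazarins), and C1' keeps its configuration because only its O–H bond reacts.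

**Compound list**

1 | 2-bromohydroquinone | Oc1ccc(O)c(Br)c1 | starting material
2 | 2-bromo-1,4-bis(methoxymethoxy)benzene | COCOc1ccc(OCOC)c(Br)c1 | intermediate
3 | chromium hexacarbonyl Cr(CO)6 | O=C=[Cr](=C=O)(=C=O)(=C=O)(=C=O)=C=O | starting material
4 | 2,5-bis(methoxymethoxy)phenyllithium (not isolated) | [Li]c1cc(OCOC)ccc1OCOC | intermediate
5 | lithium pentacarbonyl[2,5-bis(methoxymethoxy)benzoyl]chromate (not isolated) | [Li+].[O-]C(=[Cr](=C=O)(=C=O)(=C=O)(=C=O)=C=O)c1cc(OCOC)ccc1OCOC | intermediate
6 | pentacarbonyl[[2,5-bis(methoxymethoxy)phenyl](methoxy)methylidene]chromium | COC(=[Cr](=C=O)(=C=O)(=C=O)(=C=O)=C=O)c1cc(OCOC)ccc1OCOC | intermediate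
7 | 2-methylbut-3-en-2-ol | C=CC(C)(C)O | starting material
8 | (E)-but-2-enal | C/C=C/C=O | starting material
9 | (E)-4-hydroxy-4-methylpent-2-enal | CC(C)(O)/C=C/C=O | intermediate
10 | (E)-4-methyl-4-(triethylsilyloxy)pent-2-enal | CC[Si](CC)(CC)OC(C)(C)/C=C/C=O | intermediate
11 | ethynyltrimethylsilane | C#C[Si](C)(C)C | starting material
12 | methyl[(trimethylsilyl)ethynyl]zinc (not isolated) | C[Zn]C#C[Si](C)(C)C | intermediate
13 | (3R,4E)-6-methyl-6-(triethylsilyloxy)-1-(trimethylsilyl)hept-4-en-1-yn-3-ol | C[Si](C)(C)C#C[C@H](O)/C=C/C(C)(C)O[Si](CC)(CC)CC | intermediate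
14 | (3R,4E)-6-methyl-6-(triethylsilyloxy)hept-4-en-1-yn-3-ol | C#C[C@H](O)/C=C/C(C)(C)O[Si](CC)(CC)CC | intermediate
15 | (3R,4E)-6-methyl-3,6-bis(triethylsilyloxy)hept-4-en-1-yne | C#C[C@H](O[Si](CC)(CC)CC)/C=C/C(C)(C)O[Si](CC)(CC)CC | intermediate
16 | tricarbonylchromium complex of naphthol 17, Cr(CO)3 bound η6 to ring A (not isolated; metal fragment written as a separate component) | COc1cc([C@H](O[Si](CC)(CC)CC)/C=C/C(C)(C)O[Si](CC)(CC)CC)c(O)c2c(OCOC)ccc(OCOC)c12.O=C=[Cr](=C=O)=C=O | intermediate
17 | 4-methoxy-5,8-bis(methoxymethoxy)-2-[(1R,2E)-4-methyl-1,4-bis(triethylsilyloxy)pent-2-en-1-yl]naphthalen-1-ol | COc1cc([C@H](O[Si](CC)(CC)CC)/C=C/C(C)(C)O[Si](CC)(CC)CC)c(O)c2c(OCOC)ccc(OCOC)c12 | intermediate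
18 | 5,8-bis(methoxymethoxy)-2-[(1R,2E)-4-methyl-1,4-bis(triethylsilyloxy)pent-2-en-1-yl]naphthalene-1,4-dione | O=C1C=C([C@H](O[Si](CC)(CC)CC)/C=C/C(C)(C)O[Si](CC)(CC)CC)C(=O)c2c(OCOC)ccc(OCOC)c12 | intermediate
19 | 2-[(1R,2E)-1,4-dihydroxy-4-methylpent-2-en-1-yl]-5,8-dihydroxynaphthalene-1,4-dione | O=C1C=C([C@H](O)/C=C/C(C)(C)O)C(=O)c2c(O)ccc(O)c12 | intermediate
20 | (R)-2-methylbutanoic acid | CC[C@@H](C)C(=O)O | starting material
21 | (1R,2E)-1-(5,8-dihydroxy-1,4-dioxo-1,4-dihydronaphthalen-2-yl)-4-hydroxy-4-methylpent-2-en-1-yl (2R)-2-methylbutanoate | CC[C@@H](C)C(=O)O[C@H](/C=C/C(C)(C)O)C1=CC(=O)c2c(O)ccc(O)c2C1=O | target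

**Count and risks**

Total step count: 11. Longest linear sequence: 9 steps (steps 3 to 11, from 2-methylbut-3-en-2-ol 7 to the target 21).

Steps most likely to fail:

1. Step 8. Material may be lost after the annulation, because the electron-rich free naphthol can oxidise in air or ionise at its benzylic silyl ether during demetalation and chromatography. Part of the vinylcarbene may also leave the phenol-forming pathway. Fallback: setting out from 6 and 15, the benzannulation is run with Ac2O and Et3N present from the start (THF, 60 °C), so that the phenol is acylated while still bound to chromium. This gives the tricarbonylchromium complex of the naphthyl acetate F1, and air demetalation gives the air-stable 4-methoxy-5,8-bis(methoxymethoxy)-2-[(1R,2E)-4-methyl-1,4-bis(triethylsilyloxy)pent-2-en-1-yl]naphthalen-1-yl acetate F2, which can be purified. Methanolysis (K2CO3, degassed MeOH, 0 °C) followed in the same flask by PhI(OAc)2 in aqueous MeCN comes back to the route at quinone 18.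

2. Step 5. Facial discrimination in the alkynyl transfer to a γ,γ-disubstituted enal may be insufficient, or uncatalysed addition by free alkynylzinc may erode the enantiomeric purity. Fallback: setting out from enal 10, LiC≡CSiMe3 (from 11 and n-BuLi, THF, −78 °C) gives racemic (E)-6-methyl-6-(triethylsilyloxy)-1-(trimethylsilyl)hept-4-en-1-yn-3-ol F3. MnO2 (CH2Cl2, rt) oxidises it to (E)-6-methyl-6-(triethylsilyloxy)-1-(trimethylsilyl)hept-4-en-1-yn-3-one F4. Midland reduction with (R)-Alpine-Borane (B-isopinocampheyl-9-borabicyclo[3.3.1]nonane from (+)-α-pinene, neat, rt), in which the slim alkynyl group takes the small-group position, should give the (R) carbinol and comes back to the route at 13.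

3. Step 10. The tertiary allylic alcohol may ionise (allylic transposition, elimination to a diene) under the protic acid before the aryl acetals are fully cleaved. Fallback: setting out from 18, TESOTf and 2,2'-bipyridyl (CH2Cl2, 0 °C) exchange the aromatic methoxymethyl ethers for silyl ethers without free protic acid. This gives 2-[(1R,2E)-4-methyl-1,4-bis(triethylsilyloxy)pent-2-en-1-yl]-5,8-bis(triethylsilyloxy)naphthalene-1,4-dione F5, used crude. HF·pyridine in THF/pyridine at 0 °C then removes all four silyl groups and comes back to the route at 19.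

**Further compounds**

F1 | step 8 | tricarbonylchromium complex of acetate F2, Cr(CO)3 bound η6 to ring A (metal fragment written as a separate component) | COc1cc([C@H](O[Si](CC)(CC)CC)/C=C/C(C)(C)O[Si](CC)(CC)CC)c(OC(C)=O)c2c(OCOC)ccc(OCOC)c12.O=C=[Cr](=C=O)=C=O
F2 | step 8 | 4-methoxy-5,8-bis(methoxymethoxy)-2-[(1R,2E)-4-methyl-1,4-bis(triethylsilyloxy)pent-2-en-1-yl]naphthalen-1-yl acetate | COc1cc([C@H](O[Si](CC)(CC)CC)/C=C/C(C)(C)O[Si](CC)(CC)CC)c(OC(C)=O)c2c(OCOC)ccc(OCOC)c12
F3 | step 5 | racemic (E)-6-methyl-6-(triethylsilyloxy)-1-(trimethylsilyl)hept-4-en-1-yn-3-ol | C[Si](C)(C)C#CC(O)/C=C/C(C)(C)O[Si](CC)(CC)CC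
F4 | step 5 | (E)-6-methyl-6-(triethylsilyloxy)-1-(trimethylsilyl)hept-4-en-1-yn-3-one | C[Si](C)(C)C#CC(=O)/C=C/C(C)(C)O[Si](CC)(CC)CC
F5 | step 10 | 2-[(1R,2E)-4-methyl-1,4-bis(triethylsilyloxy)pent-2-en-1-yl]-5,8-bis(triethylsilyloxy)naphthalene-1,4-dione | O=C1C=C([C@H](O[Si](CC)(CC)CC)/C=C/C(C)(C)O[Si](CC)(CC)CC)C(=O)c2c(O[Si](CC)(CC)CC)ccc(O[Si](CC)(CC)CC)c12
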